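The numbers in the tables come from a simulation for substances that don't exist, and the scatter is random.

Watch the pace.

| flask | solid monomer | initiator | remark | time |
|---|---|---|---|---|
| theta | 0.80 M | 56 mM | run made earlier |  |
| zeta | 0.80 M | 88 mM | run made earlier |  |
| eta | 0.40 M | 40 mM | run made earlier |  |
| flask | 0.80 M | 40 mM |  | 15 h |

| run | time / h | monomer in chains / % | free monomer / % |
|---|---|---|---|
| theta | 0.667 | 0 | 64 |
| theta | 1.50 | 8 | 70 |
| theta | 4.00 | 26 | 70 |
| theta | 10.0 | 83 | 19 |
| zeta | 1.00 | 3 | 65 |
| zeta | 3.00 | 26 | 66 |
| zeta | 6.00 | 70 | 31 |
| zeta | 10.0 | 93 | 4 |
| eta | 2.50 | 9 | 91 |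
| eta | 5.00 | 30 | 72 |
| eta | 6.00 | 39 | 65 |
| eta | 10.0 | 65 | 37 |

(standard deviation of a reading: 1.5 percentage points)

- solid monomer is a solid; its amount is given per volume of the solution
- at the start none of the solid monomer is in solution
- free monomer is what solid monomer becomes in solution

* how much monomer in chains there is at 15 h, in percent of the solid monomer charged
* concentration of free monomer in solution at 15 h, in percent of saturation

By pace I mean the share of the free monomer that enters chains per hour, a pseudo-first-order constant, and I read it two ways. While solid is left, theta and zeta hold free monomer near 67.8% of the charge. On that plateau zeta's chains go from 3% to 26% between 1.00 h and 3.00 h, roughly the square of time, and, averaged between the plateau readings of each run, they grow 1.60 times as fast as theta's on 1.57 times the initiator, so I scale by initiator.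

The first way is eta, with the flask's initiator, whose free monomer falls from 6.00 h to 10.0 h at a pace of 0.141 h⁻¹. The second is theta, whose solid, by that square of time, lasts until about 4.45 h; theta's later fall to 19%, scaled to the flask's initiator, gives 0.164 h⁻¹.

The two part, and I distrust eta, whose free monomer at 6.00 h stands at about half of the plateau concentration read in theta and zeta. So I commit to theta: the flask's solid lasts until about 5.27 h, leaving 13.8% free at 15 h, 86.2% in chains and 20.4% of saturation.

The forecast says 83% and 25%, holding that “Theta and zeta hint that concentrated runs go somewhat faster”.

The flask gives 90.0% in chains and 14.3% of saturation.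

    free monomer + initiator → living end + monomer in chains (k = 0.300 M⁻¹ h⁻¹)
    free monomer + living end → monomer in chains + living end, rate k2*[living end]*[free monomer] (k = 6.70 M⁻¹ h⁻¹)
    solid monomer ⇌ free monomer, rate k3*(cs3 - [free monomer]) while solid is left; crystals form when [free monomer] > cs3 (solubility = 0.560 M, k = 4.00 h⁻¹)

Between 7.50 h and 15 h the flask's free monomer falls from 46.2% to 9.98%, on average a pace of 0.204 h⁻¹, faster than both my readings. A neighbour, the same flask charged with 0.32 M of solid monomer, has a charge below the plateau concentration read in theta and zeta, so there I carry eta's pace: starting from eta's 37% of its own charge at 10.0 h, this reckons 18.3% free at 15 h, and the neighbour holds 19.0%.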